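**Retrosynthetic overview**
1. Enabling feature: in the resorcinol ring the acyl-bearing carbon C2 lies between the two hydroxylated carbons C1 and C3. The unit O=C–C2(C1–O)(C3–O) is therefore an aromatised β-triketone, and the mirror plane through C2 and C5 makes C1/C3 and C4/C6 equivalent.
2. The last operation is rearomatisation (−2 H) of a 2-acylcyclohexane-1,3-dione. The key disconnection is the acyl C–C2 bond, leading back to 5-[2-(4-methoxyphenyl)-2-oxoethyl]cyclohexane-1,3-dione and 4-methylpentanoyl chloride. At the dione oxidation level C2 is the only carbon nucleophile, whereas the resorcinol itself would be acylated at C4/C6.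
3. The dione comes from Birch dearomatisation of 3,5-dimethoxyphenylacetic acid. This turns both ring methyl ethers into acid-labile enol ethers and so distinguishes them from the anisyl OMe, which arrives later with 4-methoxyphenylmagnesium bromide (Weinreb ketone synthesis).
4. Ring order: no ring is constructed, since both six-membered carbocycles are bought as arenes. The resorcinol ring is dearomatised first (step 1) and rearomatised last (step 5), the cyclohexanedione-to-resorcinol logic presumed for the biosynthesis of bacterial 2,5-disubstituted resorcinols.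

Key step: step 4

Remark: the target has no stereocentre and no stereogenic double bond, so it is one achiral species. The C5 stereocentre that appears in unsymmetrical enol derivatives (10, 12) is racemic or tautomerically labile and is erased in step 5.

Step 1
Reactants: 1 3,5-dimethoxyphenylacetic acid
Product: 2 2-(3,5-dimethoxycyclohexa-2,5-dien-1-yl)acetic acid
Conditions: Li (3.5 equiv), NH3(l)/THF, t-BuOH, −78 to −33 °C; NH4Cl; cold pH 5 buffer, EtOAc
Reagents that add atoms: none
Why: Birch reduction: the carboxylate is insulated from the ring, and the two protonations should fall on the para-related carbons C1 (side-chain carbon) and C4 (between the two C–OMe carbons), the only pair that leaves both methoxy groups on double bonds, so the 2,5-dihydro bis(enol ether) should result, whose new sp3 carbons lie on the mirror plane and are not stereocentres.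

Step 2
Reactants: 2 2-(3,5-dimethoxycyclohexa-2,5-dien-1-yl)acetic acid
Product: 4 2-(3,5-dimethoxycyclohexa-2,5-dien-1-yl)-N-methoxy-N-methylacetamide, via acyl imidazolide 3 (not isolated)
Conditions: CDI, THF, rt; then MeNH(OMe)·HCl, rt
Reagents that add atoms: N,O-dimethylhydroxylamine hydrochloride, CNOC.Cl
Why: Weinreb amide formation through an acyl imidazolide, an anhydrous and nearly neutral (imidazole-buffered) amide coupling that the acid-labile enol ethers should survive, with no stereocentre formed.

Step 3
Reactants: 4 2-(3,5-dimethoxycyclohexa-2,5-dien-1-yl)-N-methoxy-N-methylacetamide; 5 4-methoxyphenylmagnesium bromide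
Product: 8 5-[2-(4-methoxyphenyl)-2-oxoethyl]cyclohexane-1,3-dione, via magnesium hemiaminal chelate 6 (not isolated), via dienyl ketone 7 (not isolated)
Conditions: THF, 0 °C to rt; then 2 M HCl, THF, rt
Reagents that add atoms: water, O
Why: Weinreb ketone synthesis followed by enol ether hydrolysis in the same work-up: chelate 6 holds the addition at the ketone level, aqueous acid then releases ketone 7 and cleaves its two enol ethers to the vinylogous acid while the aryl methyl ether is inert, and C5 of the symmetric dione is not a stereocentre.

Step 4
Reactants: 8 5-[2-(4-methoxyphenyl)-2-oxoethyl]cyclohexane-1,3-dione; 9 4-methylpentanoyl chloride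
Product: 12 3-hydroxy-5-[2-(4-methoxyphenyl)-2-oxoethyl]-2-(4-methylpentanoyl)cyclohex-2-en-1-one (enol form of the 2-acyl-1,3-dione), via enol ester 10 (not isolated), via acylpyridinium enolate ion pair 11 (not isolated)
Conditions: Et3N (2.2 equiv), MeCN, 0 °C; then DMAP (20 mol %), 50 °C; 1 M HCl work-up
Reagents that add atoms: none
Why: Et3N-mediated O-acylation of the enol of 8 (pKa about 5) should give enol ester 10, DMAP then attacks its ester carbonyl to release ion pair 11, which recombines at C2 to form the acyl C–C2 bond, and the β-triketone (pKa about 3–4) is at once deprotonated by Et3N, which makes the transfer irreversible. The closest known reaction type is the DMAP- or cyanide-catalysed O-to-C acyl migration of cyclohexane-1,3-dione enol esters, the standard entry to 2-acylcyclohexane-1,3-diones including 5-substituted ones. No ring is closed and no lasting stereocentre is created, because C5 is racemic in 10, tautomerically averaged in 12 and flattened in step 5. The step needs C2 selectivity over O, C4/C6 and the ArCOCH2 carbon, and the substrate secures it: C2 is the only carbon flanked by two carbonyls, the other C–H acids (pKa about 19 or higher) are not ionised by Et3N, and O-acylation is reversible under DMAP while C-acylation is drained by deprotonation. The p-anisoyl ketone needs no protection, since the only intramolecular reaction open to C2, aldol addition to it, would give a bridged bicyclo[2.2.2]octanedione that cannot enolise and should revert. In one protecting-group-free operation the step completes the whole C21 skeleton and fixes the 2-acyl-1,3-dioxygenated pattern that Friedel–Crafts or Fries acylation of a 5-substituted resorcinol (C4/C6-selective) does not deliver.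

Step 5
Reactants: 12 3-hydroxy-5-[2-(4-methoxyphenyl)-2-oxoethyl]-2-(4-methylpentanoyl)cyclohex-2-en-1-one
Product: 13 1-{2,6-dihydroxy-4-[2-(4-methoxyphenyl)-2-oxoethyl]phenyl}-4-methylpentan-1-one (target)
Conditions: Hg(OAc)2 (2.2 equiv), NaOAc, AcOH, reflux; filter; 1 M HCl wash
Reagents that add atoms: none
Why: Mercuric acetate dehydrogenation of a 2-acylcyclohexane-1,3-dione to a 2-acylresorcinol: mercuration of a ring enol at C4 and loss of Hg and H across C4–C5 should give a cyclohexenedione that is a keto tautomer of the arene, and because C5–H is adjacent to all three enolisable positions (C4, C6, side-chain CH2) every possible desaturation converges on 13 by tautomerisation, leaving no stereocentre.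

**Compound list**
1 | 3,5-dimethoxyphenylacetic acid | COc1cc(CC(=O)O)cc(OC)c1 | starting material
2 | 2-(3,5-dimethoxycyclohexa-2,5-dien-1-yl)acetic acid | COC1=CC(CC(=O)O)C=C(OC)C1 | intermediate
3 | 2-(3,5-dimethoxycyclohexa-2,5-dien-1-yl)-1-(imidazol-1-yl)ethan-1-one (acyl imidazolide) | COC1=CC(CC(=O)n2ccnc2)C=C(OC)C1 | intermediate
4 | 2-(3,5-dimethoxycyclohexa-2,5-dien-1-yl)-N-methoxy-N-methylacetamide | COC1=CC(CC(=O)N(C)OC)C=C(OC)C1 | intermediate
5 | 4-methoxyphenylmagnesium bromide | COc1ccc([Mg]Br)cc1 | starting material
6 | bromomagnesium hemiaminal chelate from 4 and 5 (racemic) | COC1=CC(CC(O[Mg]Br)(N(C)OC)c2ccc(OC)cc2)C=C(OC)C1 | intermediate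
7 | 2-(3,5-dimethoxycyclohexa-2,5-dien-1-yl)-1-(4-methoxyphenyl)ethan-1-one | COC1=CC(CC(=O)c2ccc(OC)cc2)C=C(OC)C1 | intermediate
8 | 5-[2-(4-methoxyphenyl)-2-oxoethyl]cyclohexane-1,3-dione | COc1ccc(cc1)C(=O)CC1CC(=O)CC(=O)C1 | intermediate
9 | 4-methylpentanoyl chloride | CC(C)CCC(=O)Cl | starting material
10 | 5-[2-(4-methoxyphenyl)-2-oxoethyl]-3-oxocyclohex-1-en-1-yl 4-methylpentanoate (racemic) | CC(C)CCC(=O)OC1=CC(=O)CC(CC(=O)c2ccc(OC)cc2)C1 | intermediate
11 | 4-(dimethylamino)-1-(4-methylpentanoyl)pyridinium salt of the enolate of 8 | CC(C)CCC(=O)[n+]1ccc(cc1)N(C)C.COc1ccc(cc1)C(=O)CC1CC(=O)C=C([O-])C1 | intermediate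
12 | 3-hydroxy-5-[2-(4-methoxyphenyl)-2-oxoethyl]-2-(4-methylpentanoyl)cyclohex-2-en-1-one (racemic, tautomerically labile) | CC(C)CCC(=O)C1=C(O)CC(CC(=O)c2ccc(OC)cc2)CC1=O | intermediate
13 | 1-{2,6-dihydroxy-4-[2-(4-methoxyphenyl)-2-oxoethyl]phenyl}-4-methylpentan-1-one (achiral) | COc1ccc(C(=O)Cc2cc(O)c(C(=O)CCC(C)C)c(O)c2)cc1 | target

**Total step count:** 5. **Longest linear sequence:** 5 (1 → 2 → 4 → 8 → 12 → 13).

**Steps most likely to fail**

Step 5. The dehydrogenation may be sluggish or unselective. The electron-rich ring may be mercurated as it forms, or oxidation may continue at the doubly activated methylene. The fallback sets out from 12. Oxidative aromatisation with iodine in refluxing methanol, which etherifies one enol oxygen while it aromatises, should give mainly the monomethyl ether 1-{2-hydroxy-6-methoxy-4-[2-(4-methoxyphenyl)-2-oxoethyl]phenyl}-4-methylpentan-1-one F1. Chelation-directed demethylation with BCl3 (CH2Cl2, −78 to 0 °C) should then cleave only the methoxy group ortho to the ketone and spare the anisyl ether. The route is rejoined at 13.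

Step 1. The reduction may run too far, a methoxy group may be lost reductively, or the enol ethers may hydrolyse prematurely while the free acid is isolated. The fallback sets out from 1 and replaces dissolving-metal reduction by catalytic dearomatisation.
- BBr3 should give 3,5-dihydroxyphenylacetic acid F2.
- Partial hydrogenation of its resorcinol monoanion (H2, Pd/C or Rh/Al2O3, aqueous NaOH, then acid) should give (3,5-dioxocyclohexyl)acetic acid F3.
- CDI and MeNH(OMe)·HCl should give 2-(3,5-dioxocyclohexyl)-N-methoxy-N-methylacetamide F4.
- Excess 5 should first convert the dione into its inert magnesium enolate and then add to the amide. Acid work-up rejoins the route at 8.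

Step 4. The acyl transfer may stall at the O-acyl stage, or the acyl group may be lost hydrolytically on work-up. The fallback sets out from 8 and forms the same C–C bond through a temporary isoxazole ring.
- 4-Methylpentanal oxime F5 (E/Z mixture, from commercial 4-methylpentanal and hydroxylamine) is oxidised slowly with NaOCl to 4-methylpentanenitrile oxide F6.
- The nitrile oxide carbon is attacked by C2 of the enolate of 8, and cyclodehydration should give 6-[2-(4-methoxyphenyl)-2-oxoethyl]-3-(3-methylbutyl)-6,7-dihydro-1,2-benzoxazol-4(5H)-one F7.
- Reductive N–O cleavage (Mo(CO)6, MeCN/H2O, reflux) should give 2-(1-amino-4-methylpentylidene)-5-[2-(4-methoxyphenyl)-2-oxoethyl]cyclohexane-1,3-dione F8.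
- Aqueous NaOH followed by acid should hydrolyse the enamine and rejoin the route at 12.

**Further compounds**
F1 | step 5 | 1-{2-hydroxy-6-methoxy-4-[2-(4-methoxyphenyl)-2-oxoethyl]phenyl}-4-methylpentan-1-one | COc1ccc(cc1)C(=O)Cc1cc(O)c(C(=O)CCC(C)C)c(OC)c1
F2 | step 1 | 3,5-dihydroxyphenylacetic acid | OC(=O)Cc1cc(O)cc(O)c1
F3 | step 1 | (3,5-dioxocyclohexyl)acetic acid | OC(=O)CC1CC(=O)CC(=O)C1
F4 | step 1 | 2-(3,5-dioxocyclohexyl)-N-methoxy-N-methylacetamide | CON(C)C(=O)CC1CC(=O)CC(=O)C1
F5 | step 4 | 4-methylpentanal oxime (E/Z mixture) | CC(C)CCC=NO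
F6 | step 4 | 4-methylpentanenitrile oxide | CC(C)CCC#[N+][O-]
F7 | step 4 | 6-[2-(4-methoxyphenyl)-2-oxoethyl]-3-(3-methylbutyl)-6,7-dihydro-1,2-benzoxazol-4(5H)-one (racemic) | CC(C)CCc1noc2CC(CC(=O)c3ccc(OC)cc3)CC(=O)c12
F8 | step 4 | 2-(1-amino-4-methylpentylidene)-5-[2-(4-methoxyphenyl)-2-oxoethyl]cyclohexane-1,3-dione | CC(C)CCC(N)=C1C(=O)CC(CC(=O)c2ccc(OC)cc2)CC1=O
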